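**Plan**

- Locants: chromane O1, spiro C2, C3, C4, C4a, C5–C8, C8a (ring A benzene, ring B pyran); norbornane C1'–C7' with C2' = C2 and C3' the CMe2 carbon.
- Retrosynthesis cuts, in order: the C5 O–methyl bond, the two ring A–CHO bonds (C6, C8), C4–isobutyl (back to a chroman-4-one), C2–C3 of ring B (back to a diazomethyl ketone), C8a–O1 (aryl fluoride plus endo-camphenilol), and the C3 carbon from the ring A nitrile.
- Forward: ring A and the norbornane are bought. endo-Camphenilol from camphene is joined to the benzonitrile through O1, the nitrile becomes the diazoketone, and ring B closes by C–H insertion. Isobutyl addition, hydrogenation, diformylation and demethylation follow.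
- Enabling feature: C2 is a tertiary carbon α to O1. In the endo-camphenilyl aryl ether its exo C–H bond is activated by that oxygen and lies six atoms from a carbenoid carbon at C3.
- Stereochemistry: C1' and C4' come from (1S,4R)-camphene. The endo C2–O1 bond is set by exo hydride delivery to camphenilone and is kept by the SNAr step (C–O bond untouched) and by insertion with retention, which puts C3 exo. C4 is set by hydrogenation from the ring B face anti to C3'.

Key step: step 7

Assumption: (1S,4R)-camphene is used in high enantiomeric purity, since every stereocentre of the target is relayed from its two bridgeheads.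

**Route**

Step 1
Reactants: 1 (1S,4R)-camphene
Product: 3 (1R,4S)-camphenilone (3,3-dimethylbicyclo[2.2.1]heptan-2-one), via camphene ozonide 2 (not isolated)
Conditions: O3, CH2Cl2, −78 °C; then Me2S, −78 °C → rt
Reagents that add atoms: ozone, [O-][O+]=O
Why: Ozonolysis (1,3-dipolar cycloaddition of ozone to the exocyclic 1,1-disubstituted alkene, then rearrangement) gives ozonide 2, which Me2S reduces to the ketone, and the two bridgehead stereocentres are not involved.

Step 2
Reactants: 3 (1R,4S)-camphenilone
Product: 4 endo-camphenilol, (1R,2R,4S)-3,3-dimethylbicyclo[2.2.1]heptan-2-ol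
Conditions: LiAlH4, Et2O, 0 °C; H2O, aq. NaOH work-up
Reagents that add atoms: none
Why: Hydride reduction under steric approach control: the gem-dimethyl group flanks both faces equally, so hydride should attack from the exo face as in norbornanone (the endo face is screened by the C5'/C6' endo hydrogens), which sets C2 with the hydroxyl endo (2R), and the minor exo alcohol should be removable by chromatography.

Step 3
Reactants: 5 2,6-difluoro-4-hydroxybenzonitrile
Product: 6 4-(benzyloxy)-2,6-difluorobenzonitrile
Conditions: BnBr, K2CO3, DMF, rt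
Reagents that add atoms: benzyl bromide, BrCc1ccccc1
Why: Williamson ether synthesis on a phenol made acidic by the para nitrile and two fluorines, so K2CO3 suffices and benzylation should outrun any fluoride displacement by the weakly nucleophilic phenoxide.

Step 4
Reactants: 6 4-(benzyloxy)-2,6-difluorobenzonitrile; 4 endo-camphenilol
Product: 8 4-(benzyloxy)-2-methoxy-6-{[(1R,2R,4S)-3,3-dimethylbicyclo[2.2.1]heptan-2-yl]oxy}benzonitrile, via monofluoro aryl ether 7 (not isolated)
Conditions: 4, KHMDS, THF, 0 °C; add 6, 0 °C → rt; then NaOMe, MeOH–DMF, 70 °C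
Reagents that add atoms: sodium methoxide, C[O-].[Na+]
Why: Two sequential nucleophilic aromatic substitutions ortho to the nitrile: the hindered potassium alkoxide of 4 displaces one of the two equivalent fluorides and the new alkoxy group deactivates the ring enough to stop there, then the small methoxide displaces the second fluoride on heating, and because the carbinol C–O bond of 4 is never broken the endo configuration is retained.

Step 5
Reactants: 8 4-(benzyloxy)-2-methoxy-6-(endo-camphenilyloxy)benzonitrile
Product: 10 1-[4-(benzyloxy)-2-methoxy-6-(endo-camphenilyloxy)phenyl]ethan-1-one, via N–H ketimine 9 (not isolated)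
Conditions: MeMgBr, toluene–THF, 70 °C; then 2 M aq. HCl, THF, 40 °C
Reagents that add atoms: methylmagnesium bromide, C[Mg]Br; water, O
Why: Grignard addition to a nitrile gives the N-magnesio ketimine, which resists a second addition, and aqueous acid should hydrolyse ketimine 9 to the methyl ketone without harming the secondary alkyl aryl ether or the benzyl ether.

Step 6
Reactants: 10 1-[4-(benzyloxy)-2-methoxy-6-(endo-camphenilyloxy)phenyl]ethan-1-one
Product: 12 1-[4-(benzyloxy)-2-methoxy-6-(endo-camphenilyloxy)phenyl]-2-diazoethan-1-one, via trifluoroacetyl diketone 11 (not isolated)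
Conditions: LiHMDS, THF, −78 °C; CF3CO2CH2CF3; aq. HCl; then MsN3, Et3N, H2O, MeCN, rt
Reagents that add atoms: methanesulfonyl azide, CS(=O)(=O)N=[N+]=[N-]; 2,2,2-trifluoroethyl trifluoroacetate, O=C(OCC(F)(F)F)C(F)(F)F (its trifluoroacetyl group is carried only in 11)
Why: Detrifluoroacetylative diazo transfer (a Regitz diazo transfer on an activated 1,3-diketone): Claisen trifluoroacetylation of the lithium enolate gives 11, whose acidic methylene accepts the diazo group from MsN3 before the trifluoroacetyl group leaves as the N-acylsulfonamide, a standard sequence for aryl methyl ketones.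

Step 7
Reactants: 12 1-[4-(benzyloxy)-2-methoxy-6-(endo-camphenilyloxy)phenyl]-2-diazoethan-1-one
Product: 13 (2R,1'R,4'S)-7-(benzyloxy)-5-methoxy-3',3'-dimethylspiro[chromane-2,2'-bicyclo[2.2.1]heptan]-4-one (O1 endo, C3 exo)
Conditions: Rh2(OAc)4 (1 mol %), CH2Cl2, 40 °C, slow addition of 12 at high dilution
Reagents that add atoms: none
Why: Rh2(OAc)4 should extrude N2 from 12 to give an electrophilic rhodium carbenoid whose carbon (the future C3) inserts into the exo C2–H bond of the endo-camphenilyl ether through a concerted three-centre transition state with hydride-transfer character; the closest known reaction type is the dirhodium-carboxylate-catalysed insertion of 2-alkoxyaryl diazoketones into the C–H bond α to the ether oxygen to give chroman-4-ones. Ring B closes as a six-membered ring by 1,6 C–H insertion that forms the C2–C3 bond, and a five-membered alternative is excluded because the atom five positions from the carbenoid carbon is O1 itself. The new quaternary stereocentre C2 is controlled by the carbinol stereocentre set in step 2: insertion proceeds with retention, so O1 stays endo and C3 takes the exo position vacated by hydrogen. The step needs site selectivity for this tertiary C–H bond over the primary C–H bonds of the C5 methoxy group, and chemoselectivity over oxonium ylide formation. The first should be secured by the better stabilisation of developing positive charge at a tertiary α-oxy carbon and by the exposed exo position of the bond; the second by the low nucleophilicity of aryl ether oxygens conjugated to the carbonyl and by the lack of an easy onward path for a methyl oxonium ylide, which reverts. The C7 benzyloxy group is out of reach of any cyclic transition state, and slow addition at high dilution should suppress carbene dimerisation.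

Step 8
Reactants: 13 spirochroman-4-one; 14 isobutylmagnesium bromide
Product: 16 (2S,1'R,4'S)-7-(benzyloxy)-5-methoxy-3',3'-dimethyl-4-(2-methylpropyl)spiro[chromene-2,2'-bicyclo[2.2.1]heptane] (same spatial arrangement at C2; the descriptor changes only through the priority rules), via tertiary alcohol 15 (not isolated)
Conditions: 14, CeCl3 (anhydrous), THF, −78 → 0 °C; aq. NH4Cl; then PPTS (cat.), CH2Cl2, rt, dark
Reagents that add atoms: isobutylmagnesium bromide 14, CC(C)C[Mg]Br
Why: Organocerium 1,2-addition followed by E1 dehydration: the weakly basic, oxophilic cerium reagent should add to the hindered, enolisable C4 ketone without enolisation, ring B opening or β-hydride reduction, and tertiary benzylic alcohol 15, whose cation is stabilised by O1 and the C5 and C7 alkoxy groups, should lose water under mild acid to the C3=C4 alkene, so the C4 configuration of 15 is of no consequence.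

Step 9
Reactants: 16 4-isobutyl-2H-chromene
Product: 17 (2R,4S,1'R,4'S)-5-methoxy-3',3'-dimethyl-4-(2-methylpropyl)spiro[chromane-2,2'-bicyclo[2.2.1]heptan]-7-ol
Conditions: H2 (3 atm), 10% Pd/C, EtOAc–EtOH, rt
Reagents that add atoms: none
Why: Heterogeneous syn hydrogenation with concurrent hydrogenolysis of the benzyl ether: the exo methyl group on C3' sits directly beneath C3 on one face of ring B, so hydrogen should be delivered to C4 from the opposite face (syn to the C1' bridgehead hydrogen), which leaves the isobutyl group syn to C3' and sets C4 as S, and 16 is kept in the dark and reduced at once to avoid electrocyclic opening of the 2H-chromene.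

Step 10
Reactants: 17 7-hydroxy-5-methoxy-4-isobutyl spirochromane
Product: 19 (2R,4S,1'R,4'S)-7-hydroxy-5-methoxy-3',3'-dimethyl-4-(2-methylpropyl)spiro[chromane-2,2'-bicyclo[2.2.1]heptane]-6,8-dicarbaldehyde, via bis(α-chloro ether) adduct 18 (not isolated)
Conditions: Cl2CHOMe, TiCl4, CH2Cl2, −20 → 0 °C; then ice-cold aq. HCl
Reagents that add atoms: dichloromethyl methyl ether, COC(Cl)Cl; water, O
Why: Rieche formylation (Friedel–Crafts reaction of Cl2CHOMe activated by TiCl4): the titanium phenoxide formed at the C7 hydroxyl should direct the electrophile to its two ortho positions C6 and C8, the only free positions of ring A, and hydrolysis of adduct 18 releases both aldehydes, while the low temperature is chosen to spare the tertiary C2–O1 ether.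

Step 11
Reactants: 19 7-hydroxy-5-methoxy dialdehyde
Product: 20 target, (2R,4S,1'R,4'S)-5,7-dihydroxy-3',3'-dimethyl-4-(2-methylpropyl)spiro[chromane-2,2'-bicyclo[2.2.1]heptane]-6,8-dicarbaldehyde
Conditions: LiCl, DMF, 130 °C; then 1 M aq. HCl
Reagents that add atoms: none
Why: SN2 O-demethylation by chloride: the C5 methoxy group is activated by the ortho C6 and para C8 formyl groups, which stabilise the departing aryloxide, whereas the tertiary C2–O1 ether cannot react by SN2 and no Lewis or protic acid is present to ionise it, so C2 and C4 should be untouched.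

**Compound list**

1 | (1S,4R)-camphene, (1S,4R)-2,2-dimethyl-3-methylidenebicyclo[2.2.1]heptane | C=C1[C@@H]2CC[C@@H](C2)C1(C)C | starting material
2 | camphene ozonide, (1R,4S)-3,3-dimethylspiro[bicyclo[2.2.1]heptane-2,3'-[1,2,4]trioxolane], spiro carbon unassigned | C1OC2(OO1)[C@@H]1CC[C@@H](C1)C2(C)C | intermediate (not isolated)
3 | (1R,4S)-camphenilone, (1R,4S)-3,3-dimethylbicyclo[2.2.1]heptan-2-one | O=C1[C@@H]2CC[C@@H](C2)C1(C)C | intermediate
4 | endo-camphenilol, (1R,2R,4S)-3,3-dimethylbicyclo[2.2.1]heptan-2-ol | O[C@@H]1[C@@H]2CC[C@@H](C2)C1(C)C | intermediate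
5 | 2,6-difluoro-4-hydroxybenzonitrile | N#Cc1c(F)cc(O)cc1F | starting material
6 | 4-(benzyloxy)-2,6-difluorobenzonitrile | N#Cc1c(F)cc(OCc2ccccc2)cc1F | intermediate
7 | 4-(benzyloxy)-2-fluoro-6-{[(1R,2R,4S)-3,3-dimethylbicyclo[2.2.1]heptan-2-yl]oxy}benzonitrile | N#Cc1c(F)cc(OCc2ccccc2)cc1O[C@@H]1[C@@H]2CC[C@@H](C2)C1(C)C | intermediate (not isolated)
8 | 4-(benzyloxy)-2-methoxy-6-{[(1R,2R,4S)-3,3-dimethylbicyclo[2.2.1]heptan-2-yl]oxy}benzonitrile | N#Cc1c(OC)cc(OCc2ccccc2)cc1O[C@@H]1[C@@H]2CC[C@@H](C2)C1(C)C | intermediate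
9 | 1-[4-(benzyloxy)-2-methoxy-6-{[(1R,2R,4S)-3,3-dimethylbicyclo[2.2.1]heptan-2-yl]oxy}phenyl]ethan-1-imine (N-magnesio salt before work-up) | CC(=N)c1c(OC)cc(OCc2ccccc2)cc1O[C@@H]1[C@@H]2CC[C@@H](C2)C1(C)C | intermediate (not isolated)
10 | 1-[4-(benzyloxy)-2-methoxy-6-{[(1R,2R,4S)-3,3-dimethylbicyclo[2.2.1]heptan-2-yl]oxy}phenyl]ethan-1-one | CC(=O)c1c(OC)cc(OCc2ccccc2)cc1O[C@@H]1[C@@H]2CC[C@@H](C2)C1(C)C | intermediate
11 | 1-[4-(benzyloxy)-2-methoxy-6-{[(1R,2R,4S)-3,3-dimethylbicyclo[2.2.1]heptan-2-yl]oxy}phenyl]-4,4,4-trifluorobutane-1,3-dione | O=C(CC(=O)C(F)(F)F)c1c(OC)cc(OCc2ccccc2)cc1O[C@@H]1[C@@H]2CC[C@@H](C2)C1(C)C | intermediate (not isolated)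
12 | 1-[4-(benzyloxy)-2-methoxy-6-{[(1R,2R,4S)-3,3-dimethylbicyclo[2.2.1]heptan-2-yl]oxy}phenyl]-2-diazoethan-1-one | [N-]=[N+]=CC(=O)c1c(OC)cc(OCc2ccccc2)cc1O[C@@H]1[C@@H]2CC[C@@H](C2)C1(C)C | intermediate
13 | (2R,1'R,4'S)-7-(benzyloxy)-5-methoxy-3',3'-dimethylspiro[chromane-2,2'-bicyclo[2.2.1]heptan]-4-one | O=C1C[C@@]2(Oc3cc(OCc4ccccc4)cc(OC)c31)[C@@H]1CC[C@@H](C1)C2(C)C | intermediate
14 | isobutylmagnesium bromide | CC(C)C[Mg]Br | starting material
15 | (2R,1'R,4'S)-7-(benzyloxy)-5-methoxy-3',3'-dimethyl-4-(2-methylpropyl)spiro[chromane-2,2'-bicyclo[2.2.1]heptan]-4-ol, C4 unassigned | CC(C)CC1(O)C[C@@]2(Oc3cc(OCc4ccccc4)cc(OC)c31)[C@@H]1CC[C@@H](C1)C2(C)C | intermediate (not isolated)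
16 | (2S,1'R,4'S)-7-(benzyloxy)-5-methoxy-3',3'-dimethyl-4-(2-methylpropyl)spiro[chromene-2,2'-bicyclo[2.2.1]heptane] | CC(C)CC1=C[C@@]2(Oc3cc(OCc4ccccc4)cc(OC)c31)[C@@H]1CC[C@@H](C1)C2(C)C | intermediate
17 | (2R,4S,1'R,4'S)-5-methoxy-3',3'-dimethyl-4-(2-methylpropyl)spiro[chromane-2,2'-bicyclo[2.2.1]heptan]-7-ol | CC(C)C[C@H]1C[C@@]2(Oc3cc(O)cc(OC)c31)[C@@H]1CC[C@@H](C1)C2(C)C | intermediate
18 | (2R,4S,1'R,4'S)-6,8-bis[chloro(methoxy)methyl]-5-methoxy-3',3'-dimethyl-4-(2-methylpropyl)spiro[chromane-2,2'-bicyclo[2.2.1]heptan]-7-ol, side-chain centres unassigned | CC(C)C[C@H]1C[C@@]2(Oc3c(C(Cl)OC)c(O)c(C(Cl)OC)c(OC)c31)[C@@H]1CC[C@@H](C1)C2(C)C | intermediate (not isolated)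
19 | (2R,4S,1'R,4'S)-7-hydroxy-5-methoxy-3',3'-dimethyl-4-(2-methylpropyl)spiro[chromane-2,2'-bicyclo[2.2.1]heptane]-6,8-dicarbaldehyde | CC(C)C[C@H]1C[C@@]2(Oc3c(C=O)c(O)c(C=O)c(OC)c31)[C@@H]1CC[C@@H](C1)C2(C)C | intermediate
20 | (2R,4S,1'R,4'S)-5,7-dihydroxy-3',3'-dimethyl-4-(2-methylpropyl)spiro[chromane-2,2'-bicyclo[2.2.1]heptane]-6,8-dicarbaldehyde | CC(C)C[C@H]1C[C@@]2(Oc3c(C=O)c(O)c(C=O)c(O)c31)[C@@H]1CC[C@@H](C1)C2(C)C | target

**Step count and risks**

Total steps: 11. Longest linear sequence: 10 steps (camphene 1 to target 20 through steps 1, 2 and 4–11).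

Steps most likely to fail:

1. Step 7. The carbenoid may be diverted before it reaches the tertiary C2–H bond, which is flanked by the C3' gem-dimethyl group. Possible diversions are oxonium ylide formation at O1 with 1,2-shift, insertion into the methoxy C–H bonds, and dimerisation. The fallback sets out from 6 and ketone 3 and comes back at 13. It builds the C2–C3 bond by carbonyl addition and closes ring B through O1 instead. One equivalent of NaOMe (THF–MeOH, 0 °C → rt) would convert 6 into 4-(benzyloxy)-2-fluoro-6-methoxybenzonitrile F1. MeMgBr would give the ketimine 1-[4-(benzyloxy)-2-fluoro-6-methoxyphenyl]ethan-1-imine F2, hydrolysed by aqueous HCl to 1-[4-(benzyloxy)-2-fluoro-6-methoxyphenyl]ethan-1-one F3. The enolate of F3 (LiHMDS, then CeCl3, THF, −78 °C) would add to ketone 3 from the exo face, the same face hydride takes in step 2, to give the endo tertiary alcohol 1-[4-(benzyloxy)-2-fluoro-6-methoxyphenyl]-2-[(1R,2R,4S)-2-hydroxy-3,3-dimethylbicyclo[2.2.1]heptan-2-yl]ethan-1-one F4. KHMDS in THF–DMF would then close ring B by intramolecular nucleophilic aromatic substitution of the ketone-activated ortho fluoride by the tertiary alkoxide. Irreversible loss of fluoride should draw the reversible aldol forward, and the product is 13 with O1 endo and C3 exo.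

2. Step 8. Enolisation (with possible E1cB opening of ring B) or β-hydride reduction may win over 1,2-addition at the hindered, electron-rich C4 carbonyl. The fallback sets out from 13 and comes back at 16. It replaces carbonyl addition by cross-coupling. Kinetic enolisation and triflation (KHMDS, PhNTf2, THF, −78 °C) would give the enol triflate (2S,1'R,4'S)-7-(benzyloxy)-5-methoxy-3',3'-dimethylspiro[chromene-2,2'-bicyclo[2.2.1]heptan]-4-yl trifluoromethanesulfonate F5. Iron-catalysed Kumada coupling of F5 with 14 (Fe(acac)3, THF–NMP, −30 °C) would install the isobutyl group and deliver 16 directly.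

3. Step 10. The Lewis acid may ionise the tertiary C2–O1 bond, with loss of the C2 configuration or Wagner–Meerwein rearrangement of the norbornyl cation, and the second formylation of the deactivated ring may stall. The fallback sets out from 17 and comes back at 19. It uses a Vilsmeier–Haack formylation, which needs no metal Lewis acid. POCl3 in DMF (0 → 60 °C) would give the bis(iminium) salt (2R,4S,1'R,4'S)-6,8-bis[(dimethyliminio)methyl]-5-methoxy-3',3'-dimethyl-4-(2-methylpropyl)spiro[chromane-2,2'-bicyclo[2.2.1]heptan]-7-ol dichloride F6. Buffered hydrolysis (aq. NaOAc, rt) would release the dialdehyde 19.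

**Further compounds**

F1 | step 7 | 4-(benzyloxy)-2-fluoro-6-methoxybenzonitrile | N#Cc1c(F)cc(OCc2ccccc2)cc1OC
F2 | step 7 | 1-[4-(benzyloxy)-2-fluoro-6-methoxyphenyl]ethan-1-imine | CC(=N)c1c(F)cc(OCc2ccccc2)cc1OC
F3 | step 7 | 1-[4-(benzyloxy)-2-fluoro-6-methoxyphenyl]ethan-1-one | CC(=O)c1c(F)cc(OCc2ccccc2)cc1OC
F4 | step 7 | 1-[4-(benzyloxy)-2-fluoro-6-methoxyphenyl]-2-[(1R,2R,4S)-2-hydroxy-3,3-dimethylbicyclo[2.2.1]heptan-2-yl]ethan-1-one | O=C(C[C@@]2(O)[C@@H]1CC[C@@H](C1)C2(C)C)c1c(F)cc(OCc3ccccc3)cc1OC
F5 | step 8 | (2S,1'R,4'S)-7-(benzyloxy)-5-methoxy-3',3'-dimethylspiro[chromene-2,2'-bicyclo[2.2.1]heptan]-4-yl trifluoromethanesulfonate | O=S(=O)(OC1=C[C@@]2(Oc3cc(OCc4ccccc4)cc(OC)c31)[C@@H]1CC[C@@H](C1)C2(C)C)C(F)(F)F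
F6 | step 10 | (2R,4S,1'R,4'S)-6,8-bis[(dimethyliminio)methyl]-5-methoxy-3',3'-dimethyl-4-(2-methylpropyl)spiro[chromane-2,2'-bicyclo[2.2.1]heptan]-7-ol dichloride | CC(C)C[C@H]1C[C@@]2(Oc3c(C=[N+](C)C)c(O)c(C=[N+](C)C)c(OC)c31)[C@@H]1CC[C@@H](C1)C2(C)C.[Cl-].[Cl-]
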